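**Assumption:** the target (8‑methylmenaquinone‑6) has no stereocentres, so "single enantiomer" reduces to delivering all five stereogenic C=C bonds as E. (2E,6E)‑Farnesyl acetate, (2E,6E)‑farnesyl bromide and 1,7‑dimethylnaphthalene are taken as purchasable. The route is designed from known reaction types and has not been run.

## Retrosynthetic overview
1. Cut the quinone C3–CH2 bond: the target comes from the cyclopentadiene (Cp) Diels–Alder adduct of 2,8‑dimethyl‑1,4‑naphthoquinone by enolate C‑alkylation with all‑E hexaprenyl bromide, then retro‑Diels–Alder.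
2. The naphthoquinone core comes from oxidation of 1,7‑dimethylnaphthalene, so no ring is built; the only ring formed is the temporary norbornene, which is later removed.
3. The C30 all‑E chain is C15 + C15: farnesyl phenyl sulfone anion plus 12‑bromofarnesyl acetate, then reductive desulfonylation.
4. The 12‑bromide comes from E‑selective SeO2 allylic oxidation of farnesyl acetate.

## Route

**Step 1**
Reactants: 1, 1,7‑dimethylnaphthalene
Product: 2, 2,8‑dimethylnaphthalene‑1,4‑dione
Conditions: CrO3 (4–5 equiv), 80% aq AcOH, 10 → 40 °C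
Reagents that add atoms: chromium trioxide, O=[Cr](=O)=O
Why: Chromic acid arene‑to‑quinone oxidation (as in the menadione synthesis); the β‑methyl ring is the more activated and is the only ring with two free para α‑positions, so only this 1,4‑quinone can form.

**Step 2**
Reactants: 2; 3, cyclopenta‑1,3‑diene (freshly cracked)
Product: 4, racemic endo adduct 4a,5‑dimethyl‑1,4,4a,9a‑tetrahydro‑1,4‑methanoanthracene‑9,10‑dione (cis ring fusion; both C=O endo; 4a‑Me and 9a‑H exo, syn to the CH2 bridge)
Conditions: CpH (5 equiv), AcOH, rt, 48 h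
Reagents that add atoms: cyclopentadiene, C1C=CC=C1
Why: Endo‑selective Diels–Alder across the only dienophilic C=C; it masks the quinone and leaves a single enolisable α‑H (C9a), and the racemic stereocentres are erased in step 10.

**Step 3**
Reactants: 5, (2E,6E)‑farnesyl acetate
Product: 6, (2E,6E,10E)‑12‑hydroxy‑3,7,11‑trimethyldodeca‑2,6,10‑trien‑1‑yl acetate
Conditions: SeO2 (0.3 equiv), t‑BuOOH, salicylic acid (cat.), CH2Cl2, 0 °C → rt; then NaBH4, MeOH, 0 °C (returns over‑oxidised enal to the alcohol)
Reagents that add atoms: selenium dioxide, O=[Se]=O (reoxidised by tert‑butyl hydroperoxide, CC(C)(C)OO)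
Why: Sharpless SeO2 allylic oxidation (ene/[2,3]) attacks the terminal gem‑dimethyl alkene at the E‑methyl, which makes the Δ10 alkene stereogenic as E; the acetate‑deactivated Δ2 alkene is untouched.

**Step 4**
Reactants: 6
Product: 7, (2E,6E,10E)‑12‑bromo‑3,7,11‑trimethyldodeca‑2,6,10‑trien‑1‑yl acetate
Conditions: CBr4, PPh3, CH2Cl2, 0 °C
Reagents that add atoms: carbon tetrabromide, BrC(Br)(Br)Br
Why: Appel bromination of a primary allylic alcohol under neutral conditions keeps the acetate and the alkene geometry.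

**Step 5**
Reactants: 8, (2E,6E)‑farnesyl bromide; 9, sodium benzenesulfinate
Product: 10, (2E,6E)‑farnesyl phenyl sulfone
Conditions: PhSO2Na, DMF, rt
Reagents that add atoms: sodium benzenesulfinate, [Na+].[O-]S(=O)c1ccccc1
Why: SN2 S‑alkylation of sulfinate by a primary allylic bromide with retention of E geometry.

**Step 6**
Reactants: 10; 7
Product: 11, (2E,6E,10E,14E,18E)‑3,7,11,15,19,23‑hexamethyl‑13‑(phenylsulfonyl)tetracosa‑2,6,10,14,18,22‑hexaen‑1‑yl acetate (racemic at C13)
Conditions: 10, n‑BuLi (1.0 equiv), THF/DMPU, −78 °C; then 7, −78 → −40 °C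
Reagents that add atoms: none (only 7 and 10)
Why: Biellmann‑type α‑alkylation of an allyl sulfone carbanion; the soft anion reacts SN2 with the allylic bromide faster than with the acetate at −78 °C, and no alkene is touched.

**Step 7**
Reactants: 11
Product: 12, (2E,6E,10E,14E,18E)‑3,7,11,15,19,23‑hexamethyltetracosa‑2,6,10,14,18,22‑hexaen‑1‑ol (all‑E hexaprenol)
Conditions: LiBHEt3 (5 equiv), THF, 0 °C, 15 min; then PdCl2(dppp) (5 mol%), 0 °C → rt
Reagents that add atoms: none
Why: Superhydride first cleaves the acetate to the alkoxide (not ionisable by Pd); Pd‑catalysed reductive desulfonylation then delivers hydride to the less substituted π‑allyl terminus, keeping the alkene position and E geometry and removing the C13 stereocentre.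

**Step 8**
Reactants: 12
Product: 13, all‑E hexaprenyl bromide
Conditions: PBr3 (0.4 equiv), pyridine (cat.), Et2O, −10 → 0 °C; use crude
Reagents that add atoms: phosphorus tribromide, BrP(Br)Br
Why: Standard conversion of a primary allylic alcohol to the bromide at low temperature without E/Z erosion.

**Step 9**
Reactants: 4; 13
Product: 14, racemic 9a‑hexaprenyl‑4a,5‑dimethyl‑1,4,4a,9a‑tetrahydro‑1,4‑methanoanthracene‑9,10‑dione (cis‑fused; 4a‑Me and 9a‑chain both exo)
Conditions: KOt‑Bu (1.1 equiv), THF/t‑BuOH, 0 °C; then 13, 0 °C → rt, dark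
Reagents that add atoms: none (only 4 and 13)
Why: Enolate C‑alkylation at the only α‑CH, from the exo face; SN2 on the primary allylic bromide keeps the 2′E geometry and fixes the chain next to the C=O remote from the peri‑methyl.

**Step 10**
Reactants: 14
Product: 15, target: 2‑[(2E,6E,10E,14E,18E)‑3,7,11,15,19,23‑hexamethyltetracosa‑2,6,10,14,18,22‑hexaenyl]‑3,5‑dimethylnaphthalene‑1,4‑dione
Conditions: toluene, reflux (110 °C), 1 h, N2, dark
Reagents that add atoms: none
Why: Retro‑Diels–Alder expels cyclopentadiene and regenerates the quinone under neutral thermal conditions that do not isomerise the polyene.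

## Compound list
1 | 1,7‑dimethylnaphthalene | Cc1ccc2cccc(C)c2c1 | starting material
2 | 2,8‑dimethylnaphthalene‑1,4‑dione | CC1=CC(=O)c2cccc(C)c2C1=O | intermediate
3 | cyclopenta‑1,3‑diene | C1C=CC=C1 | starting material
4 | endo Cp adduct, racemic (one enantiomer drawn) | C[C@@]12C(=O)c3c(C)cccc3C(=O)[C@@H]1[C@@H]1C=C[C@H]2C1 | intermediate
5 | (2E,6E)‑farnesyl acetate | CC(=O)OC/C=C(\C)CC/C=C(\C)CCC=C(C)C | starting material
6 | (2E,6E,10E)‑12‑hydroxyfarnesyl acetate | CC(=O)OC/C=C(\C)CC/C=C(\C)CC/C=C(\C)CO | intermediate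
7 | (2E,6E,10E)‑12‑bromofarnesyl acetate | CC(=O)OC/C=C(\C)CC/C=C(\C)CC/C=C(\C)CBr | intermediate
8 | (2E,6E)‑farnesyl bromide | BrC/C=C(\C)CC/C=C(\C)CCC=C(C)C | starting material
9 | sodium benzenesulfinate | [Na+].[O-]S(=O)c1ccccc1 | starting material
10 | (2E,6E)‑farnesyl phenyl sulfone | O=S(=O)(C/C=C(\C)CC/C=C(\C)CCC=C(C)C)c1ccccc1 | intermediate
11 | C30 13‑phenylsulfonyl hexaprenyl acetate (racemic at C13) | CC(=O)OC/C=C(\C)CC/C=C(\C)CC/C=C(\C)CC(/C=C(\C)CC/C=C(\C)CCC=C(C)C)S(=O)(=O)c1ccccc1 | intermediate
12 | all‑E hexaprenol | OC/C=C(\C)CC/C=C(\C)CC/C=C(\C)CC/C=C(\C)CC/C=C(\C)CCC=C(C)C | intermediate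
13 | all‑E hexaprenyl bromide | BrC/C=C(\C)CC/C=C(\C)CC/C=C(\C)CC/C=C(\C)CC/C=C(\C)CCC=C(C)C | intermediate
14 | C9a‑hexaprenylated Cp adduct, racemic | C[C@@]12C(=O)c3c(C)cccc3C(=O)[C@]1(C/C=C(\C)CC/C=C(\C)CC/C=C(\C)CC/C=C(\C)CC/C=C(\C)CCC=C(C)C)[C@@H]1C=C[C@H]2C1 | intermediate
15 | 8‑methylmenaquinone‑6 | CC(C)=CCC/C(C)=C/CC/C(C)=C/CC/C(C)=C/CC/C(C)=C/CC/C(C)=C/CC1=C(C)C(=O)c2c(C)cccc2C1=O | target

## Summary
Total steps: 10. Longest linear sequence: 7 (steps 3, 4, 6, 7, 8, 9, 10 from farnesyl acetate).

Three steps most likely to fail, with fallbacks: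
- **Step 1** (over‑oxidation or low yield of the quinone): build the core instead by a bromine‑directed Diels–Alder of 2‑bromo‑6‑methyl‑1,4‑benzoquinone with (E)‑penta‑1,3‑diene, then Et3N‑promoted HBr loss and DDQ or MnO2 aromatisation to 2.
- **Step 3** (site selectivity between the Δ6 and Δ10 alkenes, modest yield): change the chain disconnection to C10 + C20. Geranyl acetate has only one remote trisubstituted alkene, so it gives 8‑bromogeranyl acetate cleanly, and this is coupled with geranylgeranyl phenyl sulfone made from geranylgeraniol.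
- **Step 7** (alkene migration or E/Z leakage, or allylic C–O hydrogenolysis): avoid the sulfone altogether. Couple farnesylbarium (farnesyl chloride, Rieke Ba, THF, −78 °C) α,α′‑selectively and with retention of geometry with the TBS ether of 12‑bromofarnesol, then TBAF, to reach 12.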